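The runs come from a simulation for substances that don't exist.

Start from the clock: green and grey both stop at 8.0 min, so the useful question is how much product each unit of catalyst makes per minute.

| flask | substrate | partner | free catalyst | remark | time |
|---|---|---|---|---|---|
| Wednesday's | 0.50 M | 0.34 M | 1.1 mM | run made earlier |  |
| Friday's | 0.50 M | 0.25 M | 1.1 mM | run made earlier |  |
| green | 1.0 M | 0.500 M | 1.5 mM |  | 8.0 min |
| grey | 0.50 M | 0.500 M | 1.1 mM |  | 8.0 min |

- Wednesday's (time / min: product / %): 1.33: 3.8; 2.50: 7.6; 4.00: 11.2; 5.00: 13.9
- Friday's (time / min: product / %): 0.667: 1.0; 1.50: 4.3; 3.00: 7.7; 5.00: 12.8

(each reading ± 0.5 percentage points)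

- which one finishes higher in amount of product, in percent of the substrate charged ("neither" within 2 percentage points) (green / grey / neither)
- amount of product at the end, in percent of the substrate charged, green
- amount of product at the end, in percent of the substrate charged, grey

- the analysis behind the earlier runs scatters by 0.5 percentage points, standard deviation
- no earlier run changes the charge of free catalyst; that part of a forecast is a guess

Take Wednesday's last reading, turn it into a concentration of product, and divide by the [free catalyst] charged and by the time. This gives 12.6 min⁻¹: call it the turnover rate, the mean turnover frequency on the charge. Friday's gives 11.6 min⁻¹. Now divide one by the other so that time drops out: [partner] differs by a factor of 1.36, the rate by 1.09. So carry Wednesday's value to 0.500 M of partner unchanged. Scale it with the catalyst charged too, though that is a guess, since no run varies it.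

Now reckon two ways. The first holds the turnover rate constant, whatever [substrate] does. The second makes the rate follow [substrate], with 0.0299 min⁻¹ from the same reading. For grey, whose [substrate] matches the runs, they give 22.2% and 21.3%. Both rest on one reading, so their nearness is no check on that reading; it shows that the choice of way moves grey by 0.95 percentage points.

For green they part: 15.2% against 27.9%. Look for the cheat in Wednesday's own run. Its two equal spans of 2.50 min gain 7.6% and 6.3 points, a ratio of 0.829. The second way expects 0.928, the first expects 1, and each reading scatters by 0.5 points, so the run convicts neither. My own reckoning therefore takes the middle for green, 21.5%, and calls the pair neither, loosely.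

The forecast differs. It says green, with grey 24% (21.5% to 27%) and green 27% (17% to 34%), this last “assuming first order in substrate and in catalyst”.

The flasks give green 21.1% and grey 21.4%: neither.

    catalyst intermediate D → catalyst intermediate E (k = 148 min⁻¹)
    partner + free catalyst ⇌ catalyst intermediate A (K = 2.60 M⁻¹, k = 455 M⁻¹ min⁻¹)
    catalyst intermediate A ⇌ by-product + catalyst intermediate B (K = 3.18 M, k = 615 min⁻¹)
    substrate + catalyst intermediate C ⇌ catalyst intermediate D (K = 1.20 M⁻¹, k = 56.2 M⁻¹ min⁻¹)
    catalyst intermediate B → catalyst intermediate C (k = 144 min⁻¹)
    catalyst intermediate E → free catalyst + product (k = 139 min⁻¹)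

Reckon the turnover rate back from these results. Grey gives 12.2 min⁻¹, close to the 12.6 min⁻¹ carried from Wednesday. Green gives 17.6 min⁻¹, which is 1.44 times grey's, with twice the substrate and 1.5 mM rather than 1.1 mM of free catalyst charged. So each way cheated on green: the first came out lower than the flask and the second higher. Carry the rate to the neighbour, which is grey with 1.90 mM of free catalyst: it gives 38.4%. That neighbour turns 34.7% of the substrate charged into product, a mean turnover rate of 11.4 min⁻¹.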